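## Retrosynthetic overview

- 17 ⇐ 16 (ester cleavage) ⇐ 15 (ring A by aldol, C3–C4) ⇐ 13 (ring D by ketyl–olefin closure, C16–C13) ⇐ 11 (γ-lactone by Michael addition, C4–C5) ⇐ 7 (C1–C3 unit added to the C10 ketone).
- Ring B is not made as a cyclopentane. It is carried as the six-membered ring of methoxy-p-quinone 2, which builds ring C and the C8/C9 stereocentres by a catalytic enantioselective Diels–Alder reaction (4), and is then contracted (4 → 7) with C7 pushed out of the ring as the ester carbon.
- Enabling feature: in ring B, C6 carries the C7 carboxyl, lies between C5–H and the quaternary C8, and is 1,3 to the oxygen-bearing C10. C7, C6, C5 and C10 thus map onto the C(=O)–C(OMe)=CH–C(=O) unit of the quinone and C8 onto its allyl-bearing carbon, so a 1,2-shift of C8 from C7 to C6 with loss of methoxide gives the ring B keto enoate directly.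
- Order of ring formation: C (with the six-membered precursor of B) → B (contraction) → lactone → D → A.

Key step: step 3

Locants: gibberellin numbering of the target is used for all intermediates (in 4: C1 = C7, C2 = C6, C3 = C5, C4 = C10, C4a = C9, C8a = C8, C5–C8 = C11–C14); β is the face of ring B that bears H-5 and H-9.

Assumption: the (R)-prolinol-derived oxazaborolidinium catalyst is taken to deliver 4 and not its enantiomer; if the facial sense is the opposite, the (S)-catalyst is used.

## Route

Step 1
Reactants: 1 2-allyl-6-methoxyphenol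
Product: 2 2-allyl-6-methoxy-1,4-benzoquinone
Conditions: Co(salen) [Co(C16H14N2O2)] (10 mol %), O2 (1 atm), DMF, 23 °C
Reagents that add atoms: dioxygen, O=O
Why: Aerobic cobalt–salen oxidation of a 2,6-disubstituted phenol with a free para position is a standard entry to the p-quinone, and the allyl group is inert.

Step 2
Reactants: 2 2-allyl-6-methoxy-1,4-benzoquinone; 3 buta-1,3-diene
Product: 4 (4aR,8aS)-8a-allyl-2-methoxy-4a,5,8,8a-tetrahydronaphthalene-1,4-dione
Conditions: 3 (5 equiv), (R)-3,3-diphenyl-1-(o-tolyl)tetrahydropyrrolo[1,2-c][1,3,2]oxazaborole·HNTf2 (20 mol %), CH2Cl2, −78 → −40 °C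
Reagents that add atoms: none
Why: Catalytic enantioselective quinone Diels–Alder reaction: the methoxy-bearing double bond is deactivated as a vinylogous ester, so the diene adds to the allyl-bearing one, suprafacial addition gives the cis ring fusion (allyl and H syn) that is the C8/C9 relationship of the target, and the chiral Lewis acid on the C10 carbonyl selects the face and so sets C8 (S) and C9 (R).

Step 3
Reactants: 4 (4aR,8aS)-8a-allyl-2-methoxy-4a,5,8,8a-tetrahydronaphthalene-1,4-dione
Product: 7 methyl (3aS,7aR)-3a-allyl-1-oxo-3a,4,7,7a-tetrahydro-1H-indene-3-carboxylate, via sodium hemiketal alkoxide 5 (not isolated), via ring-contracted sodium enolate 6 (not isolated)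
Conditions: NaOMe (0.3 equiv), MeOH, 60 °C; AcOH quench
Reagents that add atoms: sodium methoxide, [Na+].[O-]C
Why: Proposed new method: methoxide adds to the C7 ketone of 4, the only carbonyl that is not deactivated as a vinylogous ester, and alkoxide 5 pushes its quaternary neighbour C8 in a 1,2-shift onto C6, the β-carbon of the C10 enone, to give enolate 6, which expels the C6 methoxide and so makes the step irreversible; the closest known reactions are the benzilic ester rearrangement and the quasi-Favorskii (semibenzilic) ring contraction, here with a vinylogous ester carbon as migration terminus and methoxide as leaving group. No ring is closed between chain ends: the five-membered ring B arises from the six-membered quinone ring by this 1,2-shift, a ring contraction by one atom in which C7 leaves the ring as the ester carbon. No stereocentre is created, since C8 migrates with retention and C9, epimerisable next to the C10 ketone, should stay cis because a cis-fused hydrindenone is much less strained than its trans isomer. The step needs addition at C7 and not at C10, and migration of C8 and not of C9: the C10 carbonyl is a vinylogous ester that forms no stable adduct, only the shift to the methoxy-bearing carbon can end in loss of a leaving group, and a quaternary carbon migrates better than a tertiary one. In one operation the step makes ring B, brings C7 to the ester oxidation level, uncovers the C5=C6 acceptor for the lactone closure and keeps the C10 ketone, and the methoxy group that steered the Diels–Alder reaction serves as the leaving group.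

Step 4
Reactants: 7 methyl (3aS,7aR)-3a-allyl-1-oxo-3a,4,7,7a-tetrahydro-1H-indene-3-carboxylate; 8 2-(2-bromoethyl)-1,3-dioxolane
Product: 11 methyl (1S,3aS,7aR)-3a-allyl-1-[2-(1,3-dioxolan-2-yl)ethyl]-1-(propanoyloxy)-3a,4,7,7a-tetrahydro-1H-indene-3-carboxylate, via alkylmagnesium bromide 9 (not isolated), via bromomagnesium tertiary alkoxide 10 (not isolated)
Conditions: 8, Mg, THF, 23 °C; CeCl3, THF, −78 °C, then 7; then (EtCO)2O, DMAP (cat.), −78 → 23 °C
Reagents that add atoms: propionic anhydride, CCC(=O)OC(=O)CC
Why: Organocerium 1,2-addition to an enolisable conjugated ketone leaves the ester untouched, attack on the convex β face of the cis-fused bicycle (anti to C11 and ring C) puts the new C10 oxygen α and C1 β, and the tertiary alkoxide (written as its magnesium salt 10) is acylated in the same flask.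

Step 5
Reactants: 11 methyl (1S,3aS,7aR)-3a-allyl-1-[2-(1,3-dioxolan-2-yl)ethyl]-1-(propanoyloxy)-3a,4,7,7a-tetrahydro-1H-indene-3-carboxylate
Product: 12 tricyclic 19,10-lactone methyl ester (C4–C5 bond formed; 8β-allyl; ring C 12-ene; 10β-dioxolanylethyl; 5β-H; 6β-CO2Me)
Conditions: KOt-Bu (0.3 equiv), t-BuOH–THF, 0 → 23 °C
Reagents that add atoms: none
Why: Intramolecular Michael addition of the propionate enolate to the C5=C6 enoate (5-exo-trig at the acceptor, with the enolate double bond inside the new ring, a slower mode that the reversible conditions tolerate and that is known for acyloxy-tethered closures to cis-fused γ-lactones), in which the tether from the α-oxygen at C10 forces C4 onto the α face of C5 (H-5 β) and the equilibrating alkoxide lets C6 settle with the ester β, trans to C4 (the C4 epimers converge in step 9).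

Step 6
Reactants: 12 tricyclic 19,10-lactone methyl ester (8β-allyl)
Product: 13 methyl ketone (8β-(2-oxopropyl) analogue of 12)
Conditions: PdCl2 (10 mol %), CuCl (20 mol %), O2 (1 atm), DMF–H2O (7:1), 23 °C
Reagents that add atoms: water, O
Why: Wacker oxidation is selective for the terminal alkene of the allyl group over the 1,2-disubstituted ring C alkene and gives the methyl ketone by Markovnikov attack of water; no stereocentre is formed.

Step 7
Reactants: 13 methyl ketone (8β-(2-oxopropyl) analogue of 12)
Product: 14 tetracyclic tertiary alcohol (ring D closed; 16-OH exo and 16-CH3 endo; dioxolane intact)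
Conditions: SmI2 (2.5 equiv), HMPA (8 equiv), t-BuOH (2 equiv), THF, 0 → 23 °C
Reagents that add atoms: none
Why: SmI2-mediated ketyl–olefin cyclization (5-exo-trig) of the C16 ketyl onto C13 of the ring C alkene, in which the tether from C8 allows only the bridged bicyclo[3.2.1]octane (fixing C13) and the bulky O–Sm group sits exo, anti to the developing C12 radical, so that the hydroxyl ends exo and the methyl endo as in the target.

Step 8
Reactants: 14 tetracyclic tertiary alcohol (dioxolane)
Product: 15 C3 aldehyde (10β-(3-oxopropyl) compound)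
Conditions: PPTS (cat.), acetone–H2O, 50 °C
Reagents that add atoms: water, O
Why: Mild acid-catalysed acetal hydrolysis frees the C3 aldehyde while lactone, ester and tertiary alcohol are stable; no stereocentre is touched.

Step 9
Reactants: 15 C3 aldehyde (10β-(3-oxopropyl) compound)
Product: 16 target gibberellin 7-methyl ester
Conditions: KHMDS (2.1 equiv), 18-crown-6, THF, −78 → −30 °C; AcOH quench
Reagents that add atoms: none
Why: Intramolecular aldol addition (6-(enolexo)-exo-trig) that closes ring A: after the C16 alkoxide has formed, the lactone enolate, generated directly or by proton transfer from the reversibly formed and unproductive aldehyde enolate, adds to the C3 aldehyde, which can reach only the convex face of C4 (this fixes C4), and the non-chelated potassium enolate should place the C3–O bond anti to the lactone carbonyl, i.e. axial 3β.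

Step 10
Reactants: 16 target gibberellin 7-methyl ester
Product: 17 target gibberellin (free 7-carboxylic acid)
Conditions: n-PrSLi (5 equiv), HMPA, 23 °C; then aq. HCl to pH 3
Reagents that add atoms: none
Why: SN2 demethylation of the hindered methyl ester by thiolate avoids hydroxide, which would open the lactone and could epimerise C3 by retro-aldol reaction; no stereocentre is touched.

## Compound list

1 | 2-allyl-6-methoxyphenol | C=CCc1cccc(OC)c1O | starting material
2 | 2-allyl-6-methoxy-1,4-benzoquinone | O=C1C=C(OC)C(=O)C(CC=C)=C1 | intermediate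
3 | buta-1,3-diene | C=CC=C | starting material
4 | (4aR,8aS)-8a-allyl-2-methoxy-4a,5,8,8a-tetrahydronaphthalene-1,4-dione (cis ring fusion) | O=C1[C@@H]2CC=CC[C@]2(CC=C)C(=O)C(OC)=C1 | intermediate
5 | sodium hemiketal alkoxide (methoxide adduct at the C7 carbonyl of 4) | O=C1[C@@H]2CC=CC[C@]2(CC=C)C([O-])(OC)C(OC)=C1.[Na+] | intermediate (not isolated)
6 | ring-contracted sodium enolate (C8 shifted to C6, methoxy still on C6) | [O-]C=1[C@@H]2CC=CC[C@]2(CC=C)C(OC)(C(=O)OC)C=1.[Na+] | intermediate (not isolated)
7 | methyl (3aS,7aR)-3a-allyl-1-oxo-3a,4,7,7a-tetrahydro-1H-indene-3-carboxylate (cis ring fusion) | O=C1[C@@H]2CC=CC[C@]2(CC=C)C(C(=O)OC)=C1 | intermediate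
8 | 2-(2-bromoethyl)-1,3-dioxolane | BrCCC1OCCO1 | starting material
9 | [2-(1,3-dioxolan-2-yl)ethyl]magnesium bromide | Br[Mg]CCC1OCCO1 | intermediate (not isolated)
10 | bromomagnesium tertiary alkoxide (C10 adduct of 7, oxygen α) | Br[Mg]O[C@]1(CCC2OCCO2)[C@@H]2CC=CC[C@]2(CC=C)C(C(=O)OC)=C1 | intermediate (not isolated)
11 | methyl (1S,3aS,7aR)-3a-allyl-1-[2-(1,3-dioxolan-2-yl)ethyl]-1-(propanoyloxy)-3a,4,7,7a-tetrahydro-1H-indene-3-carboxylate | CCC(=O)O[C@]1(CCC2OCCO2)[C@@H]2CC=CC[C@]2(CC=C)C(C(=O)OC)=C1 | intermediate
12 | tricyclic 19,10-lactone methyl ester: 4-methyl on the convex face, 5β-H, 6β-CO2Me, 8β-allyl, 9β-H, 10β-[2-(1,3-dioxolan-2-yl)ethyl], ring C 12-ene | C[C@H]1C(=O)O[C@]2(CCC5OCCO5)[C@@H]3CC=CC[C@]3(CC=C)[C@@H](C(=O)OC)[C@@H]21 | intermediate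
13 | methyl ketone: as 12 with 8β-(2-oxopropyl) in place of allyl | C[C@H]1C(=O)O[C@]2(CCC5OCCO5)[C@@H]3CC=CC[C@]3(CC(C)=O)[C@@H](C(=O)OC)[C@@H]21 | intermediate
14 | tetracyclic tertiary alcohol: rings B, C, D and lactone as in the target (16-OH exo, 16-CH3 endo), ring A open, 10β-[2-(1,3-dioxolan-2-yl)ethyl], 7-methyl ester | C[C@H]1C(=O)O[C@]2(CCC5OCCO5)[C@@H]3CC[C@@H]4C[C@]3(C[C@@]4(C)O)[C@@H](C(=O)OC)[C@@H]21 | intermediate
15 | C3 aldehyde: as 14 with 10β-(3-oxopropyl) | C[C@H]1C(=O)O[C@]2(CCC=O)[C@@H]3CC[C@@H]4C[C@]3(C[C@@]4(C)O)[C@@H](C(=O)OC)[C@@H]21 | intermediate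
16 | target gibberellin 7-methyl ester (3β-OH, 16-OH exo, 19,10-lactone, 6β-CO2Me) | C[C@@]12C(=O)O[C@]3(CC[C@@H]1O)[C@@H]1CC[C@@H]4C[C@]1(C[C@@]4(C)O)[C@@H](C(=O)OC)[C@@H]32 | intermediate
17 | target gibberellin: 3β,16-dihydroxy 19,10-lactone with free 6β-carboxylic acid (16-OH exo, 16-CH3 endo) | C[C@@]12C(=O)O[C@]3(CC[C@@H]1O)[C@@H]1CC[C@@H]4C[C@]1(C[C@@]4(C)O)[C@@H](C(=O)O)[C@@H]32 | target

## Totals

Total step count: 10. Longest linear sequence: 10 steps (1 → 17).

## Steps most likely to fail

**Step 3 (proposed new method).** The 1,2-shift may not take place because the migrating ring bond overlaps poorly with the π system of the acceptor. Methoxide may also add at the other carbonyl and move C9 instead, or add reversibly to the product enone.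

Fallback (known chemistry, ring B still made by contraction), from 4 back to 7: SmI2 in THF–MeOH at −78 °C should reduce the ene-dione and cleave the α-methoxy group to give (4aS,8aR)-4a-allyl-2,3,4a,5,8,8a-hexahydronaphthalene-1,4-dione F1. Ethylene glycol with PPTS in benzene should ketalise only the less hindered C10 ketone and give the C10 mono-dioxolane of the cis-dione F2. Direct diazo transfer (2,4,6-triisopropylbenzenesulfonyl azide, KOH, Bu4NBr, 18-crown-6, benzene) at the only enolisable position of the C7 ketone should give the C6 diazo ketone F3. Irradiation in MeOH should bring about the photochemical Wolff rearrangement to the ring-contracted methyl ester ketal F4. LDA and PhSeBr in THF at −78 °C should selenenylate C6, the only acidic position, and give the C6 phenylselenide F5. Aqueous hydrogen peroxide with pyridine in CH2Cl2 should then eliminate the selenoxide towards C5, the only neighbour that carries hydrogen, and give the unsaturated ester ketal F6. Aqueous HCl in acetone should free the C10 ketone and return 7.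

**Step 7.** The ketyl may be reduced to the secondary alcohol before it cyclises, or it may close in the 6-endo mode to the bicyclo[2.2.2]octane.

Fallback, from 13 back to 14: KHMDS and PhNTf2 in THF at −78 °C should deprotonate the methyl group of the ketone and give the enol triflate F7. Heck cyclization (Pd(OAc)2, PPh3, K2CO3, DMF, 80 °C; 5-exo onto C13, then β-hydride elimination towards C11, the only neighbour with a syn hydrogen) should give the 16-methylene 11-ene tetracycle F8. Mukaiyama hydration (Co(acac)2, PhSiH3, O2, i-PrOH), which is selective for the 1,1-disubstituted alkene, should place oxygen on the exo face of the tertiary C16 radical and give the 11-ene tertiary alcohol F9. Hydrogenation (hydrogen at 1 atm, Pd/C, EtOAc) should saturate C11=C12 and return 14.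

**Step 9.** The aldehyde may be attacked from the wrong face (equatorial 3α-alcohol through a chelated transition state), and enolisation of the aldehyde may lower conversion.

Fallback, from 15 back to 16: an equilibrating aldol closure (KOt-Bu, t-BuOH–THF) should close ring A with the hydroxyl mainly equatorial, giving the 3-epi (3α-hydroxy) 7-methyl ester F10. Oxidation with 1,1,1-triacetoxy-1,1-dihydro-1,2-benziodoxol-3(1H)-one should give the 3-oxo 7-methyl ester F11. LiBH(s-Bu)3 in THF at −78 °C should deliver hydride along the equatorial direction and give the axial 3β-alcohol 16.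

Further compounds
F1 | step 3 | (4aS,8aR)-4a-allyl-2,3,4a,5,8,8a-hexahydronaphthalene-1,4-dione | O=C1[C@@H]2CC=CC[C@]2(CC=C)C(=O)CC1
F2 | step 3 | C10 mono-dioxolane of the cis-dione | O=C1CCC3(OCCO3)[C@@H]2CC=CC[C@]12CC=C
F3 | step 3 | C6 diazo ketone | O=C1C(=[N+]=[N-])CC3(OCCO3)[C@@H]2CC=CC[C@]12CC=C
F4 | step 3 | ring-contracted methyl ester ketal | COC(=O)C1CC3(OCCO3)[C@@H]2CC=CC[C@]12CC=C
F5 | step 3 | C6 phenylselenide | COC(=O)C1([Se]c4ccccc4)CC3(OCCO3)[C@@H]2CC=CC[C@]12CC=C
F6 | step 3 | unsaturated ester ketal | COC(=O)C1=CC3(OCCO3)[C@@H]2CC=CC[C@]12CC=C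
F7 | step 7 | enol triflate | C[C@H]1C(=O)O[C@]2(CCC5OCCO5)[C@@H]3CC=CC[C@]3(CC(=C)OS(=O)(=O)C(F)(F)F)[C@@H](C(=O)OC)[C@@H]21
F8 | step 7 | 16-methylene 11-ene tetracycle | C[C@H]1C(=O)O[C@]2(CCC5OCCO5)[C@@H]3C=C[C@@H]4C[C@]3(CC4=C)[C@@H](C(=O)OC)[C@@H]21
F9 | step 7 | 11-ene tertiary alcohol | C[C@H]1C(=O)O[C@]2(CCC5OCCO5)[C@@H]3C=C[C@@H]4C[C@]3(C[C@@]4(C)O)[C@@H](C(=O)OC)[C@@H]21
F10 | step 9 | 3-epi (3α-hydroxy) 7-methyl ester | C[C@@]12C(=O)O[C@]3(CC[C@H]1O)[C@@H]1CC[C@@H]4C[C@]1(C[C@@]4(C)O)[C@@H](C(=O)OC)[C@@H]32
F11 | step 9 | 3-oxo 7-methyl ester | C[C@@]12C(=O)O[C@]3(CCC1=O)[C@@H]1CC[C@@H]4C[C@]1(C[C@@]4(C)O)[C@@H](C(=O)OC)[C@@H]32
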